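**Plan**

- Retrosynthetic cuts, in this order: the two MOM ethers and the TBS ether; the C8–CH2 bond of the prenyl group (Stille coupling on a C8 iodide); the C2=C3 double bond of ring C (ring-closing metathesis); the C4–C3 bond (1-arylvinyl Grignard reagent plus aldehyde); then C4a–CHO, C6–CH2 and C8–Si on ring A (three directed lithiations).
- Enabling feature: ring C has a single C=C, C2=C3, lying between O1 and the aryl-bearing carbon alpha to the C4 ketone. It can therefore be opened into an O1 vinyl ether on C8a and an alpha-aryl vinyl ketone on the neighbouring C4a.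
- Forward order: ring A is bought (5-methoxyresorcinol) and substituted at C8, C6 and C4a one lithiation at a time; ring B arrives with the Grignard reagent; ring C is closed by metathesis; the prenyl group goes on only afterwards, because its alkene would otherwise close onto the vinyl ether. C8 carries iodine (made from a blocking silyl group) through the metathesis.
- Stereochemistry: the single (S)-carbinol centre comes from (R)-2-isopropyloxirane, opened at its CH2 terminus so that the stereogenic C–O bond is never broken.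

Key step: step 13

Assumption: (R)-2-isopropyloxirane is taken as a purchasable single enantiomer; alcohol 18 is formed as both epimers at the new carbinol carbon, which converge in step 12.

**Route**

Step 1
Reactants: 1 5-methoxyresorcinol
Product: 2 1-methoxy-3,5-bis(methoxymethoxy)benzene
Conditions: NaH, MOMCl, DMF, 0 °C to rt
Reagents that add atoms: chloromethyl methyl ether, COCCl
Why: Williamson-type O-alkylation of both phenoxides gives the bis-MOM ether, whose acetal groups then serve as directing groups for lithiation.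

Step 2
Reactants: 2 1-methoxy-3,5-bis(methoxymethoxy)benzene
Product: 4 [4-methoxy-2,6-bis(methoxymethoxy)phenyl]trimethylsilane, via aryllithium 3 (not isolated)
Conditions: n-BuLi, THF, 0 °C; then TMSCl, −78 °C to rt
Reagents that add atoms: chlorotrimethylsilane, C[Si](C)(C)Cl
Why: Directed ortho-metalation should take place at the carbon flanked by the two OMOM groups (the future C8), and the silyl quench blocks that site and stores it as a latent iodide.

Step 3
Reactants: 4 [4-methoxy-2,6-bis(methoxymethoxy)phenyl]trimethylsilane, 5 (R)-2-isopropyloxirane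
Product: 7 (2S)-1-[6-methoxy-2,4-bis(methoxymethoxy)-3-(trimethylsilyl)phenyl]-3-methylbutan-2-ol, via aryllithium 6 (not isolated)
Conditions: n-BuLi, THF, 0 °C; then 5, BF3·OEt2, −78 °C; H2O
Reagents that add atoms: none
Why: Directed ortho-metalation at one of the two equivalent sites between OMe and OMOM, then BF3-assisted SN2 opening of the epoxide at its CH2 terminus, leaves the epoxide stereocentre untouched; it is named S in the product only because CH2Ar now ranks below isopropyl.

Step 4
Reactants: 7 (2S)-1-[6-methoxy-2,4-bis(methoxymethoxy)-3-(trimethylsilyl)phenyl]-3-methylbutan-2-ol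
Product: 8 tert-butyl({(2S)-1-[6-methoxy-2,4-bis(methoxymethoxy)-3-(trimethylsilyl)phenyl]-3-methylbutan-2-yl}oxy)dimethylsilane
Conditions: TBSCl, imidazole, DMF, 40 °C
Reagents that add atoms: tert-butyldimethylsilyl chloride, CC(C)(C)[Si](C)(C)Cl
Why: Imidazole-promoted silylation protects the secondary alcohol against the later lithiation, Grignard and oxidation steps without touching the aryl MOM ethers.

Step 5
Reactants: 8 tert-butyl({(2S)-1-[6-methoxy-2,4-bis(methoxymethoxy)-3-(trimethylsilyl)phenyl]-3-methylbutan-2-yl}oxy)dimethylsilane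
Product: 10 3-[(2S)-2-(tert-butyldimethylsilyloxy)-3-methylbutyl]-2-methoxy-4,6-bis(methoxymethoxy)-5-(trimethylsilyl)benzaldehyde, via aryllithium 9 (not isolated)
Conditions: s-BuLi, TMEDA, THF, −78 °C; then DMF, −78 to 0 °C; H2O
Reagents that add atoms: N,N-dimethylformamide, CN(C)C=O
Why: The last ring hydrogen lies between OMe and OMOM, so directed ortho-metalation has only this site, and formylation of the aryllithium with DMF installs the future C4 carbon on C4a.

Step 6
Reactants: 10 3-[(2S)-2-(tert-butyldimethylsilyloxy)-3-methylbutyl]-2-methoxy-4,6-bis(methoxymethoxy)-5-(trimethylsilyl)benzaldehyde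
Product: 11 3-[(2S)-2-(tert-butyldimethylsilyloxy)-3-methylbutyl]-5-iodo-2-methoxy-4,6-bis(methoxymethoxy)benzaldehyde
Conditions: ICl, CH2Cl2, −78 to 0 °C; aq. Na2S2O3
Reagents that add atoms: iodine monochloride, ICl
Why: Ipso-iododesilylation is fast at a carbon that is ortho, ortho and para to three oxygens, and doing it here, before any alkene or ring B is present, leaves ICl no competing nucleophile and removes the acid-labile aryl–silicon bond before the dealkylation of step 7.

Step 7
Reactants: 11 3-[(2S)-2-(tert-butyldimethylsilyloxy)-3-methylbutyl]-5-iodo-2-methoxy-4,6-bis(methoxymethoxy)benzaldehyde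
Product: 12 3-[(2S)-2-(tert-butyldimethylsilyloxy)-3-methylbutyl]-6-hydroxy-5-iodo-2-methoxy-4-(methoxymethoxy)benzaldehyde
Conditions: MgBr2·OEt2, Et2O–toluene, 0 °C to rt; H2O
Reagents that add atoms: none
Why: Chelation-controlled Lewis-acid cleavage of an acetal: magnesium held between the formyl oxygen and the ortho OMOM group lets bromide open only that O–CH2–O unit, whereas the distant C7 MOM ether, the methyl ether and the TBS ether have no such activation.

Step 8
Reactants: 12 3-[(2S)-2-(tert-butyldimethylsilyloxy)-3-methylbutyl]-6-hydroxy-5-iodo-2-methoxy-4-(methoxymethoxy)benzaldehyde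
Product: 13 3-[(2S)-2-(tert-butyldimethylsilyloxy)-3-methylbutyl]-6-(ethenyloxy)-5-iodo-2-methoxy-4-(methoxymethoxy)benzaldehyde
Conditions: 2,4,6-trivinylcyclotriboroxane–pyridine complex, Cu(OAc)2 (2 equiv), pyridine, CH2Cl2, rt
Reagents that add atoms: 2,4,6-trivinylcyclotriboroxane–pyridine complex, C=CB1OB(C=C)OB(C=C)O1.c1ccncc1
Why: Chan–Lam-type oxidative O-vinylation of a phenol with a vinylboron reagent on divalent copper runs at room temperature and tolerates the aldehyde, the aryl iodide and both acid-labile ethers.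

Step 9
Reactants: 14 4'-hydroxyacetophenone
Product: 15 1-[4-(methoxymethoxy)phenyl]ethanone
Conditions: MOMCl, K2CO3, acetone, rt
Reagents that add atoms: chloromethyl methyl ether, COCCl
Why: O-alkylation of the phenoxide masks the ring B hydroxyl as the same acetal that is removed at the end.

Step 10
Reactants: 15 1-[4-(methoxymethoxy)phenyl]ethanone
Product: 16 1-(1-bromoethenyl)-4-(methoxymethoxy)benzene
Conditions: (PhO)3P, Br2, Et3N, CH2Cl2, −60 °C to reflux
Reagents that add atoms: bromine, BrBr
Why: Ketone-to-vinyl-bromide conversion with the triphenyl phosphite–bromine reagent (halophosphonium activation of the carbonyl oxygen, bromide addition, amine-promoted elimination) is established for aryl methyl ketones, and the excess Et3N keeps the medium free of HBr so the acetal should survive.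

Step 11
Reactants: 13 3-[(2S)-2-(tert-butyldimethylsilyloxy)-3-methylbutyl]-6-(ethenyloxy)-5-iodo-2-methoxy-4-(methoxymethoxy)benzaldehyde, 16 1-(1-bromoethenyl)-4-(methoxymethoxy)benzene
Product: 18 1-{3-[(2S)-2-(tert-butyldimethylsilyloxy)-3-methylbutyl]-6-(ethenyloxy)-5-iodo-2-methoxy-4-(methoxymethoxy)phenyl}-2-[4-(methoxymethoxy)phenyl]prop-2-en-1-ol (both C1 epimers), via alkenylmagnesium bromide 17 (not isolated)
Conditions: 16, Mg, THF, rt to 40 °C, decant from Mg; then 13, THF, −78 to 0 °C; H2O
Reagents that add atoms: none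
Why: Grignard formation from the 1-bromoalkene and 1,2-addition to the aldehyde form the C4–C3 bond; an alkenylmagnesium reagent does not exchange with the aryl iodide at low temperature, and the uncontrolled carbinol centre is erased in step 12.

Step 12
Reactants: 18 1-{3-[(2S)-2-(tert-butyldimethylsilyloxy)-3-methylbutyl]-6-(ethenyloxy)-5-iodo-2-methoxy-4-(methoxymethoxy)phenyl}-2-[4-(methoxymethoxy)phenyl]prop-2-en-1-ol
Product: 19 1-{3-[(2S)-2-(tert-butyldimethylsilyloxy)-3-methylbutyl]-6-(ethenyloxy)-5-iodo-2-methoxy-4-(methoxymethoxy)phenyl}-2-[4-(methoxymethoxy)phenyl]prop-2-en-1-one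
Conditions: Dess–Martin periodinane, NaHCO3, CH2Cl2, 0 °C to rt
Reagents that add atoms: none
Why: Dess–Martin oxidation of the benzylic, allylic alcohol under bicarbonate buffer spares the acid-sensitive vinyl ether; the enone is taken on at once in dilute solution because alpha-aryl vinyl ketones dimerise on standing.

Step 13
Reactants: 19 1-{3-[(2S)-2-(tert-butyldimethylsilyloxy)-3-methylbutyl]-6-(ethenyloxy)-5-iodo-2-methoxy-4-(methoxymethoxy)phenyl}-2-[4-(methoxymethoxy)phenyl]prop-2-en-1-one
Product: 20 6-[(2S)-2-(tert-butyldimethylsilyloxy)-3-methylbutyl]-8-iodo-5-methoxy-7-(methoxymethoxy)-3-[4-(methoxymethoxy)phenyl]chromen-4-one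
Conditions: RuCl2(H2IMes)(=CH-C6H4-2-OiPr) (second-generation Hoveyda–Grubbs catalyst, 10 mol%), toluene (0.005 M), 100 °C, Ar sparge
Reagents that add atoms: none
Why: Proposed new method: the ruthenium alkylidene exchanges with the unhindered, electron-rich O-vinyl group to give the oxygen-stabilised carbene Ru=CH–OAr, which undergoes [2+2] cycloaddition with the 1,1-disubstituted enone alkene on the neighbouring ring A carbon so that the carbene carbon bonds to the aryl-bearing alpha carbon and ruthenium to the terminal CH2; cycloreversion of the ruthenacyclobutane releases the chromone and Ru=CH2, and ethylene leaves the hot solution. The closest known reactions are ring-closing metatheses of aryl vinyl ethers to benzofurans and chromenes and of aryl acrylates to coumarins, none of which pairs an enol ether with an alpha-aryl enone. Ring C closes as a six-membered ring by formation of the C2=C3 double bond, C2 and C3 becoming ring atoms while the two terminal CH2 groups are expelled. No stereocentre is formed, and the (S)-carbinol centre in the C6 side chain is remote and untouched. The step needs ring closure to outrun intermolecular metathesis of the vinyl ether and hetero-Diels–Alder dimerisation of the enone; the ortho placement of the two alkenes on C8a and C4a, the high dilution, the polarity match of an electron-rich carbene with an electron-poor alkene and the gain of the aromatic 4-pyranone should secure this, and no third alkene competes because C8 bears iodine and not the prenyl group.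

Step 14
Reactants: 20 6-[(2S)-2-(tert-butyldimethylsilyloxy)-3-methylbutyl]-8-iodo-5-methoxy-7-(methoxymethoxy)-3-[4-(methoxymethoxy)phenyl]chromen-4-one, 21 tributyl(3-methylbut-2-enyl)stannane
Product: 22 6-[(2S)-2-(tert-butyldimethylsilyloxy)-3-methylbutyl]-5-methoxy-7-(methoxymethoxy)-3-[4-(methoxymethoxy)phenyl]-8-(3-methylbut-2-enyl)chromen-4-one
Conditions: Pd(PPh3)4 (10 mol%), DMF, 90 °C
Reagents that add atoms: none
Why: Stille coupling: oxidative addition of the C8–I bond to zerovalent palladium, transmetalation of the prenyl group from tin and reductive elimination should give the linear 8-prenyl compound, as in prenylations of iodinated flavonoids.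

Step 15
Reactants: 22 6-[(2S)-2-(tert-butyldimethylsilyloxy)-3-methylbutyl]-5-methoxy-7-(methoxymethoxy)-3-[4-(methoxymethoxy)phenyl]-8-(3-methylbut-2-enyl)chromen-4-one
Product: 23 7-hydroxy-6-[(2S)-2-hydroxy-3-methylbutyl]-3-(4-hydroxyphenyl)-5-methoxy-8-(3-methylbut-2-enyl)chromen-4-one (CNP0323282.1)
Conditions: HCl (1.25 M in MeOH), 40 °C
Reagents that add atoms: none
Why: Acid-catalysed transacetalisation of both aryl MOM ethers and methanolysis of the TBS ether occur under conditions mild enough to leave the prenyl alkene, the C5 methyl ether and the carbinol stereocentre unchanged.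

**Compound list**

1 | 5-methoxyresorcinol | COc1cc(O)cc(O)c1 | starting material
2 | 1-methoxy-3,5-bis(methoxymethoxy)benzene | COCOc1cc(OC)cc(OCOC)c1 | intermediate
3 | [4-methoxy-2,6-bis(methoxymethoxy)phenyl]lithium (not isolated) | COCOc1cc(OC)cc(OCOC)c1[Li] | intermediate
4 | [4-methoxy-2,6-bis(methoxymethoxy)phenyl]trimethylsilane | COCOc1cc(OC)cc(OCOC)c1[Si](C)(C)C | intermediate
5 | (R)-2-isopropyloxirane | CC(C)[C@@H]1CO1 | starting material
6 | [6-methoxy-2,4-bis(methoxymethoxy)-3-(trimethylsilyl)phenyl]lithium (not isolated) | COCOc1c([Li])c(OC)cc(OCOC)c1[Si](C)(C)C | intermediate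
7 | (2S)-1-[6-methoxy-2,4-bis(methoxymethoxy)-3-(trimethylsilyl)phenyl]-3-methylbutan-2-ol | COc1cc(OCOC)c([Si](C)(C)C)c(OCOC)c1C[C@H](O)C(C)C | intermediate
8 | tert-butyl({(2S)-1-[6-methoxy-2,4-bis(methoxymethoxy)-3-(trimethylsilyl)phenyl]-3-methylbutan-2-yl}oxy)dimethylsilane | COc1cc(OCOC)c([Si](C)(C)C)c(OCOC)c1C[C@H](O[Si](C)(C)C(C)(C)C)C(C)C | intermediate
9 | {3-[(2S)-2-(tert-butyldimethylsilyloxy)-3-methylbutyl]-2-methoxy-4,6-bis(methoxymethoxy)-5-(trimethylsilyl)phenyl}lithium (not isolated) | COc1c([Li])c(OCOC)c([Si](C)(C)C)c(OCOC)c1C[C@H](O[Si](C)(C)C(C)(C)C)C(C)C | intermediate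
10 | 3-[(2S)-2-(tert-butyldimethylsilyloxy)-3-methylbutyl]-2-methoxy-4,6-bis(methoxymethoxy)-5-(trimethylsilyl)benzaldehyde | COc1c(C=O)c(OCOC)c([Si](C)(C)C)c(OCOC)c1C[C@H](O[Si](C)(C)C(C)(C)C)C(C)C | intermediate
11 | 3-[(2S)-2-(tert-butyldimethylsilyloxy)-3-methylbutyl]-5-iodo-2-methoxy-4,6-bis(methoxymethoxy)benzaldehyde | COc1c(C=O)c(OCOC)c(I)c(OCOC)c1C[C@H](O[Si](C)(C)C(C)(C)C)C(C)C | intermediate
12 | 3-[(2S)-2-(tert-butyldimethylsilyloxy)-3-methylbutyl]-6-hydroxy-5-iodo-2-methoxy-4-(methoxymethoxy)benzaldehyde | COc1c(C=O)c(O)c(I)c(OCOC)c1C[C@H](O[Si](C)(C)C(C)(C)C)C(C)C | intermediate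
13 | 3-[(2S)-2-(tert-butyldimethylsilyloxy)-3-methylbutyl]-6-(ethenyloxy)-5-iodo-2-methoxy-4-(methoxymethoxy)benzaldehyde | COc1c(C=O)c(OC=C)c(I)c(OCOC)c1C[C@H](O[Si](C)(C)C(C)(C)C)C(C)C | intermediate
14 | 4'-hydroxyacetophenone | CC(=O)c1ccc(O)cc1 | starting material
15 | 1-[4-(methoxymethoxy)phenyl]ethanone | COCOc1ccc(C(C)=O)cc1 | intermediate
16 | 1-(1-bromoethenyl)-4-(methoxymethoxy)benzene | COCOc1ccc(C(Br)=C)cc1 | intermediate
17 | {1-[4-(methoxymethoxy)phenyl]ethenyl}magnesium bromide (not isolated) | COCOc1ccc(C(=C)[Mg]Br)cc1 | intermediate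
18 | 1-{3-[(2S)-2-(tert-butyldimethylsilyloxy)-3-methylbutyl]-6-(ethenyloxy)-5-iodo-2-methoxy-4-(methoxymethoxy)phenyl}-2-[4-(methoxymethoxy)phenyl]prop-2-en-1-ol, both C1 epimers | COc1c(C(O)C(=C)c2ccc(OCOC)cc2)c(OC=C)c(I)c(OCOC)c1C[C@H](O[Si](C)(C)C(C)(C)C)C(C)C | intermediate
19 | 1-{3-[(2S)-2-(tert-butyldimethylsilyloxy)-3-methylbutyl]-6-(ethenyloxy)-5-iodo-2-methoxy-4-(methoxymethoxy)phenyl}-2-[4-(methoxymethoxy)phenyl]prop-2-en-1-one | COc1c(C(=O)C(=C)c2ccc(OCOC)cc2)c(OC=C)c(I)c(OCOC)c1C[C@H](O[Si](C)(C)C(C)(C)C)C(C)C | intermediate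
20 | 6-[(2S)-2-(tert-butyldimethylsilyloxy)-3-methylbutyl]-8-iodo-5-methoxy-7-(methoxymethoxy)-3-[4-(methoxymethoxy)phenyl]chromen-4-one | COc1c(C[C@H](O[Si](C)(C)C(C)(C)C)C(C)C)c(OCOC)c(I)c2occ(-c3ccc(OCOC)cc3)c(=O)c12 | intermediate
21 | tributyl(3-methylbut-2-enyl)stannane | CCCC[Sn](CCCC)(CCCC)CC=C(C)C | starting material
22 | 6-[(2S)-2-(tert-butyldimethylsilyloxy)-3-methylbutyl]-5-methoxy-7-(methoxymethoxy)-3-[4-(methoxymethoxy)phenyl]-8-(3-methylbut-2-enyl)chromen-4-one | COc1c(C[C@H](O[Si](C)(C)C(C)(C)C)C(C)C)c(OCOC)c(CC=C(C)C)c2occ(-c3ccc(OCOC)cc3)c(=O)c12 | intermediate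
23 | 7-hydroxy-6-[(2S)-2-hydroxy-3-methylbutyl]-3-(4-hydroxyphenyl)-5-methoxy-8-(3-methylbut-2-enyl)chromen-4-one (CNP0323282.1) | COc1c(C[C@H](O)C(C)C)c(O)c(CC=C(C)C)c2occ(-c3ccc(O)cc3)c(=O)c12 | target

**Totals**

Total step count: 15. Longest linear sequence: 13 steps (steps 1–8 and 11–15, from 5-methoxyresorcinol); steps 9 and 10 prepare the ring B bromide.

**Steps most likely to fail, with fallbacks**

Step 13. The oxygen-stabilised ruthenium carbene may be too stable to turn over on the hindered, electron-poor 1,1-disubstituted alkene, so that the enone oligomerises before ring C closes. The fallback uses no metathesis and sets out from salicylaldehyde 12. Treatment of 12 with 2.5 equiv of Grignard reagent 17 in THF (the first equivalent is spent on the phenol) should give the phenolic allylic alcohol 1-{3-[(2S)-2-(tert-butyldimethylsilyloxy)-3-methylbutyl]-6-hydroxy-5-iodo-2-methoxy-4-(methoxymethoxy)phenyl}-2-[4-(methoxymethoxy)phenyl]prop-2-en-1-ol F1. Oxidation with MnO2 in CH2Cl2 should give the hydroxy enone 1-{3-[(2S)-2-(tert-butyldimethylsilyloxy)-3-methylbutyl]-6-hydroxy-5-iodo-2-methoxy-4-(methoxymethoxy)phenyl}-2-[4-(methoxymethoxy)phenyl]prop-2-en-1-one F2, which is not isolated: with a little Et3N the phenol adds to the enone terminus (6-endo oxa-Michael addition) to give the isoflavanone 6-[(2S)-2-(tert-butyldimethylsilyloxy)-3-methylbutyl]-8-iodo-5-methoxy-7-(methoxymethoxy)-3-[4-(methoxymethoxy)phenyl]chroman-4-one F3 as both C3 epimers. Dehydrogenation of F3 with DDQ in dioxane at 90 °C returns to the route at 20.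

Step 14. Transmetalation through the gamma carbon of the allylic stannane would deliver the 1,1-dimethylallyl isomer, and oxidative addition at the doubly ortho-substituted iodide may be slow enough for protodeiodination to compete. The fallback sets out from 20: Stille coupling with allyltributylstannane and Pd(PPh3)4 in DMF, where allyl transposition changes nothing, should give 8-allyl-6-[(2S)-2-(tert-butyldimethylsilyloxy)-3-methylbutyl]-5-methoxy-7-(methoxymethoxy)-3-[4-(methoxymethoxy)phenyl]chromen-4-one F4. Cross-metathesis of F4 with excess 2-methylbut-2-ene and RuCl2(H2IMes)(PCy3)(=CHPh) (second-generation Grubbs catalyst) in CH2Cl2 at 40 °C returns to the route at 22.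

Step 8. Copper-mediated O–C coupling may stall at a phenoxide that is flanked by iodine and held in a hydrogen bond to the formyl group. The fallback sets out from 12: alkylation with excess 1,2-dibromoethane and K2CO3 in DMF at 60 °C should give 6-(2-bromoethoxy)-3-[(2S)-2-(tert-butyldimethylsilyloxy)-3-methylbutyl]-5-iodo-2-methoxy-4-(methoxymethoxy)benzaldehyde F5. E2 elimination of HBr from F5 with KOtBu in THF at 0 °C (the aldehyde has no alpha hydrogen) returns to the route at 13.

**Further compounds**

F1 | step 13 | 1-{3-[(2S)-2-(tert-butyldimethylsilyloxy)-3-methylbutyl]-6-hydroxy-5-iodo-2-methoxy-4-(methoxymethoxy)phenyl}-2-[4-(methoxymethoxy)phenyl]prop-2-en-1-ol | COc1c(C(O)C(=C)c2ccc(OCOC)cc2)c(O)c(I)c(OCOC)c1C[C@H](O[Si](C)(C)C(C)(C)C)C(C)C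
F2 | step 13 | 1-{3-[(2S)-2-(tert-butyldimethylsilyloxy)-3-methylbutyl]-6-hydroxy-5-iodo-2-methoxy-4-(methoxymethoxy)phenyl}-2-[4-(methoxymethoxy)phenyl]prop-2-en-1-one | COc1c(C(=O)C(=C)c2ccc(OCOC)cc2)c(O)c(I)c(OCOC)c1C[C@H](O[Si](C)(C)C(C)(C)C)C(C)C
F3 | step 13 | 6-[(2S)-2-(tert-butyldimethylsilyloxy)-3-methylbutyl]-8-iodo-5-methoxy-7-(methoxymethoxy)-3-[4-(methoxymethoxy)phenyl]chroman-4-one | COc1c(C[C@H](O[Si](C)(C)C(C)(C)C)C(C)C)c(OCOC)c(I)c2OCC(c3ccc(OCOC)cc3)C(=O)c12
F4 | step 14 | 8-allyl-6-[(2S)-2-(tert-butyldimethylsilyloxy)-3-methylbutyl]-5-methoxy-7-(methoxymethoxy)-3-[4-(methoxymethoxy)phenyl]chromen-4-one | COc1c(C[C@H](O[Si](C)(C)C(C)(C)C)C(C)C)c(OCOC)c(CC=C)c2occ(-c3ccc(OCOC)cc3)c(=O)c12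
F5 | step 8 | 6-(2-bromoethoxy)-3-[(2S)-2-(tert-butyldimethylsilyloxy)-3-methylbutyl]-5-iodo-2-methoxy-4-(methoxymethoxy)benzaldehyde | COc1c(C=O)c(OCCBr)c(I)c(OCOC)c1C[C@H](O[Si](C)(C)C(C)(C)C)C(C)C
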